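If each substrate that reacts takes one reagent with it, then in a flask charged one to one the two stay equal, and the reciprocal of their concentration climbs in a straight line with time. That gave me the bench rule for early readings: the reacted share is t/(t+τ), where t is the time and τ the time at which reacted and unreacted substrate are equal, and τ shortens in proportion as the charged concentration rises.

| flask | substrate | reagent | temperature | remark | time |
|---|---|---|---|---|---|
| oak | 0.021 M | 1 equiv | 18 °C | run made earlier |  |
| larch | 0.033 M | 1 equiv | 34 °C | run made earlier |  |
| noon | 0.015 M | 1.00 equiv | 40 °C |  | 12 h |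
| dusk | 0.015 M | 1.00 equiv | 25 °C |  | 12 h |
| spring | 0.015 M | 1.00 equiv | 10 °C |  | 12 h |

| run | time / h | mono adduct / % |
|---|---|---|
| oak | 2.00 | 11 |
| oak | 6.00 | 24 |
| oak | 8.00 | 27 |
| oak | 15.0 | 32 |
| oak | 25.0 | 36 |
| oak | 30.0 | 34 |
| larch | 0.833 | 19 |
| larch | 1.33 | 27 |
| larch | 2.00 | 35 |
| larch | 4.00 | 26 |
| larch | 6.00 | 26 |
| larch | 10.0 | 17 |

(standard deviation of a reading: 2 percentage points)

- a reading or a percentage of mono adduct counts all its forms, free or not

- which flask leads in amount of mono adduct, in percent of the substrate charged ("all alike" within 1.5 percentage points) (noon / dusk / spring / all alike)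
- how much mono adduct is there at the end, in percent of the substrate charged: noon
- how much mono adduct is there at the end, in percent of the substrate charged: dusk
- how much mono adduct is there at the end, in percent of the substrate charged: spring

The first oak reading gave τ = 16.2 h and the first larch reading gave 3.55 h. Counting all reacted substrate as mono adduct, the rule promised 60.7 % in oak at 25.0 h, but the reading was 36 %, a ratio of 0.593, so the rule had stopped working and mono adduct was being lost.

I therefore solved both ends and joined them. Supply of mono adduct runs at x·x/τ, with x the unreacted share, and loss runs at y/L, with y the mono adduct and L a loss time. At a crest the two are equal, so L = yτ/(x·x). As readings, with their scatter, the oak crest at 25.0 h gave L = 37.7 h and the larch crest at 2.00 h gave 3.04 h. Going 0.438 of the way from oak's temperature to larch's on a logarithmic scale, I reckoned for dusk τ = 14.2 h and L = 12.5 h, which put x at 54.2 % after 12 h. Then y = x·x·L/τ came to 25.9 %; this is the balance level, the amount of mono adduct in dusk at which supply equals loss at that moment, and since my L was about as long as the run, I took it as a moving level and not as a steady state.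

The forecast named dusk as leader, with 12 % for noon, 28 % for dusk and 20 % for spring. It read oak's plateau otherwise than I did, as “reagent exhaustion caps the mono adduct”, and its dusk figure stood above mine.

    substrate + reagent → mono adduct + by-product (k = 0.313 M⁻¹ min⁻¹, Ea = 71.0 kJ mol⁻¹)
    substrate + reagent → other mono adduct + by-product (k = 0.0173 M⁻¹ min⁻¹, Ea = 70.0 kJ mol⁻¹)
    reagent + mono adduct → double product + by-product (k = 0.00631 M⁻¹ min⁻¹, Ea = 65.0 kJ mol⁻¹)
    reagent + other mono adduct → double product + by-product (k = 0.423 M⁻¹ min⁻¹, Ea = 78.0 kJ mol⁻¹)
    mono adduct → over-reaction product (k = 0.00942 min⁻¹, Ea = 106 kJ mol⁻¹)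
    crystals ⇌ mono adduct, rate k6*(cs6 - [mono adduct]) while solid is left; crystals form when [mono adduct] > cs6 (solubility = 11.0 mM, k = 0.0751 min⁻¹)
    (constants at 40 °C)

The flask that led was dusk, with 27.0 % against 3.17 % in noon and 14.9 % in spring. In dusk, substrate and reagent went on forming mono adduct while mono adduct turned into over-reaction product, and 53 % of the substrate and 17.6 % of over-reaction product stood at the end. Dissolved mono adduct was made 2.94 times as fast as it was used at 4.11 h, and that ratio was 0.976 at 12.0 h, with the amount beside my balance level of 25.9 %. The neighbour with 0.250 equiv of reagent kept 86 % of its substrate and 43 % of its reagent, which gives a balance level of 8.20 %, and it held 8.27 %.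

(All runs are simulated with made-up constants, noise included.)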